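Numbering: C1 (quaternary, CH3), C2, C3, C4 (carbinol bearing isopropyl), C5 (ring-fusion CH), C6 (CH–O–acyl), C7, C8 (C–CH3) and C9 (CH), both in the oxirane, C10. The five-membered ring is C1–C2–C3–C4–C5 and the seven-membered ring is C1–C5–C6–C7–C8–C9–C10.
Enabling feature: the fusion carbon C5 lies between carbinol C4 and oxygenated C6, and C9 carries oxygen. C5/C6 can therefore be read as an alkyne attached to C4, and C1/C10/C9/C8/C7 as a vinylcyclopropane with a siloxy group on C9. The chain C4–C3–C2 links the two.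
Retrosynthetic cuts, in order: benzyl ether, oxirane C8–O/C9–O, ester C6O–C(=O), C5–H and C6–O (back to C5=C6), C8–CH3, then C1–C5 and C6–C7 together, then the alkyne (from an epoxy chloride), C3–C4 and finally C9–C10.
Forward: the open chain is joined at C9–C10 (alkenyllithium plus cyclopropanone) and at C3–C4 (Suzuki–Miyaura). One rhodium-catalysed (5+2) cycloaddition closes the five- and seven-membered rings together, and the oxirane is the last ring.
Stereochemistry: C4 comes from a Sharpless epoxidation, C1 from C4 in the cycloaddition, C6 from C4–OH-directed epoxidation, and C5 from hydrogen transfer opposite the angular methyl group. C8 and C9 come from peracid attack opposite the C1 methyl and C6 ester groups.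

Key step: step 13

Remark on the chemistry: read from the SMILES, the target is 1R,4R,5S,6R,8R,9S. C1–CH3, C4–OH and C6–O lie on one face (β); H5 and the oxirane oxygen lie on the other (α). An oxirane on a seven-membered ring must be cis-fused, so it is made by direct epoxidation of a C8=C9 alkene.

Step 1
Reactants: 1 tert-butyl(but-3-yn-1-yloxy)dimethylsilane
Product: 3 (E)-tert-butyl[(4-iodo-3-methylbut-3-en-1-yl)oxy]dimethylsilane, via vinylalane 2 (not isolated)
Conditions: Me3Al, Cp2ZrCl2 (25 mol %), CH2Cl2, 0 °C to rt; then I2, THF, −30 to 0 °C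
Reagents that add atoms: trimethylaluminium C[Al](C)C; iodine [I][I]
Why: Zirconium-catalysed Negishi carboalumination adds CH3 and Al syn with the metal at the terminus, and iodinolysis with retention gives the E iodide that fixes the C1=C10 geometry.

Step 2
Reactants: 4 (1-ethoxycyclopropoxy)trimethylsilane
Product: 5 1-ethoxycyclopropan-1-ol
Conditions: MeOH, rt
Reagents that add atoms: none
Why: Methanolysis of the labile trimethylsilyl acetal frees the hemiacetal, the usual storable cyclopropanone equivalent.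

Step 3
Reactants: 3 (E)-tert-butyl[(4-iodo-3-methylbut-3-en-1-yl)oxy]dimethylsilane; 5 1-ethoxycyclopropan-1-ol
Product: 9 1-[(1E)-4-(tert-butyldimethylsilyloxy)-2-methylbut-1-en-1-yl]cyclopropan-1-ol, via vinyllithium 6 (not isolated), via magnesium hemiacetalate 7 (not isolated), via cyclopropanone 8 (not isolated)
Conditions: 3, t-BuLi (2.1 equiv), Et2O, −78 °C; separately 5, MeMgBr (1.0 equiv), THF, 0 °C; combine at −78 °C, warm to rt
Reagents that add atoms: none
Why: Iodine–lithium exchange keeps the alkene geometry, and the magnesium hemiacetalate releases cyclopropanone, whose strained carbonyl group should take up the alkenyl metal by 1,2-addition (organometal addition to a cyclopropanone hemiacetal).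

Step 4
Reactants: 9 1-[(1E)-4-(tert-butyldimethylsilyloxy)-2-methylbut-1-en-1-yl]cyclopropan-1-ol
Product: 10 tert-butyl{1-[(1E)-4-(tert-butyldimethylsilyloxy)-2-methylbut-1-en-1-yl]cyclopropoxy}dimethylsilane
Conditions: TBSCl, imidazole, DMAP (cat.), DMF, rt
Reagents that add atoms: tert-butyldimethylsilyl chloride CC(C)(C)[Si](C)(C)Cl
Why: This is a standard silylation, in which the cyclopropanol oxygen is less hindered than an ordinary tertiary one and the basic medium avoids acid-induced ring expansion.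

Step 5
Reactants: 10 tert-butyl{1-[(1E)-4-(tert-butyldimethylsilyloxy)-2-methylbut-1-en-1-yl]cyclopropoxy}dimethylsilane
Product: 11 (3E)-4-[1-(tert-butyldimethylsilyloxy)cyclopropyl]-3-methylbut-3-en-1-ol
Conditions: HF·pyridine, pyridine, THF, 0 °C
Reagents that add atoms: none
Why: Buffered fluoride cleaves the unhindered primary silyl ether much faster than the tertiary one (selective desilylation).

Step 6
Reactants: 11 (3E)-4-[1-(tert-butyldimethylsilyloxy)cyclopropyl]-3-methylbut-3-en-1-ol
Product: 12 tert-butyl{1-[(1E)-4-iodo-2-methylbut-1-en-1-yl]cyclopropoxy}dimethylsilane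
Conditions: PPh3, imidazole, I2, CH2Cl2, 0 °C
Reagents that add atoms: iodine [I][I]
Why: Appel-type iodination under buffered conditions converts only the primary alcohol and leaves the alkene and the siloxycyclopropane alone.

Step 7
Reactants: 13 3-methylbut-1-yne
Product: 15 4-methylpent-2-yn-1-ol, via lithium acetylide 14 (not isolated)
Conditions: n-BuLi, THF, −78 °C; (CH2O)n, −78 °C to rt
Reagents that add atoms: paraformaldehyde, as formaldehyde C=O
Why: Hydroxymethylation of a lithium acetylide with formaldehyde supplies C6, C5, C4 and the isopropyl group.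

Step 8
Reactants: 15 4-methylpent-2-yn-1-ol
Product: 17 (Z)-3-iodo-4-methylpent-2-en-1-ol, via cyclic alkenylalanate 16 (not isolated)
Conditions: NaAlH2(OCH2CH2OMe)2, THF, 0 °C to rt; then I2, THF, −78 °C
Reagents that add atoms: iodine [I][I]
Why: Alkoxide-directed trans-hydroalumination places aluminium on C4 inside a five-membered chelate, so iodinolysis with retention gives only the Z 3-iodo allylic alcohol.

Step 9
Reactants: 12 tert-butyl{1-[(1E)-4-iodo-2-methylbut-1-en-1-yl]cyclopropoxy}dimethylsilane; 17 (Z)-3-iodo-4-methylpent-2-en-1-ol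
Product: 20 (2E,6E)-7-[1-(tert-butyldimethylsilyloxy)cyclopropyl]-6-methyl-3-(propan-2-yl)hepta-2,6-dien-1-ol, via alkyllithium 18 (not isolated), via methoxyborate 19 (not isolated)
Conditions: 12, t-BuLi (2.1 equiv), Et2O, −78 °C; 9-MeO-9-BBN, THF, −78 °C to rt; then 17, Pd(dppf)Cl2 (5 mol %), K3PO4 (aq), DMF, rt
Reagents that add atoms: none
Why: B-alkyl Suzuki–Miyaura coupling of the borate proceeds with retention at the alkenyl iodide and tolerates the free hydroxyl group, so the chain ends cis and the isopropyl group trans to CH2OH.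

Step 10
Reactants: 20 (2E,6E)-7-[1-(tert-butyldimethylsilyloxy)cyclopropyl]-6-methyl-3-(propan-2-yl)hepta-2,6-dien-1-ol
Product: 21 [(2R,3R)-3-{(3E)-4-[1-(tert-butyldimethylsilyloxy)cyclopropyl]-3-methylbut-3-en-1-yl}-3-(propan-2-yl)oxiran-2-yl]methanol
Conditions: Ti(OiPr)4 (10 mol %), D-(−)-diisopropyl tartrate (12 mol %), t-BuOOH, 4 Å molecular sieves, CH2Cl2, −20 °C
Reagents that add atoms: tert-butyl hydroperoxide CC(C)(C)OO
Why: Sharpless asymmetric epoxidation touches only the allylic alcohol, and with the D-(−)-tartrate an E-3,3-disubstituted substrate of the geraniol type gives the 2R,3R oxirane, which sets C4.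

Step 11
Reactants: 21 [(2R,3R)-3-{(3E)-4-[1-(tert-butyldimethylsilyloxy)cyclopropyl]-3-methylbut-3-en-1-yl}-3-(propan-2-yl)oxiran-2-yl]methanol
Product: 22 (2S,3R)-2-(chloromethyl)-3-{(3E)-4-[1-(tert-butyldimethylsilyloxy)cyclopropyl]-3-methylbut-3-en-1-yl}-3-(propan-2-yl)oxirane
Conditions: PPh3, CCl4, NaHCO3, reflux
Reagents that add atoms: tetrachloromethane ClC(Cl)(Cl)Cl
Why: Appel chlorination of the primary alcohol under neutral conditions leaves the oxirane intact, and the descriptor at the CH carbon changes only because of priorities.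

Step 12
Reactants: 22 (2S,3R)-2-(chloromethyl)-3-{(3E)-4-[1-(tert-butyldimethylsilyloxy)cyclopropyl]-3-methylbut-3-en-1-yl}-3-(propan-2-yl)oxirane
Product: 24 (3R,6E)-7-[1-(tert-butyldimethylsilyloxy)cyclopropyl]-6-methyl-3-(propan-2-yl)hept-6-en-1-yn-3-ol, via lithium chloroallyl alkoxide 23 (not isolated)
Conditions: n-BuLi (3.5 equiv), THF, −78 to −20 °C
Reagents that add atoms: none
Why: Base-induced double elimination of a 2,3-epoxy chloride (oxirane opening to the chloroallylic alkoxide, then loss of HCl) gives the terminal alkyne without touching the C4–O bond, so the configuration is retained.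

Step 13
Reactants: 24 (3R,6E)-7-[1-(tert-butyldimethylsilyloxy)cyclopropyl]-6-methyl-3-(propan-2-yl)hept-6-en-1-yn-3-ol
Product: 25 (3R,8aR)-7-(tert-butyldimethylsilyloxy)-8a-methyl-3-(propan-2-yl)-1,2,3,5,6,8a-hexahydroazulen-3-ol
Conditions: [Rh(CO)2Cl]2 (5 mol %), ClCH2CH2Cl (0.02 M), 60 °C, argon
Reagents that add atoms: none
Why: Monovalent rhodium binds the vinylcyclopropane and cleaves the strained C9–C7 bond to a σ-alkyl/π-allyl rhodacyclohexene of trivalent rhodium, the linked alkyne inserts at the allyl terminus to make C1–C5, and reductive elimination from the eight-membered rhodacycle makes C6–C7 and returns the catalyst. This is the known rhodium-catalysed intramolecular (5+2) cycloaddition of alkynes with vinylcyclopropanes, for which terminal alkynes, 1-oxygenated cyclopropanes and methyl-substituted alkenes that end as angular methyl groups are all documented. The five-membered ring closes 5-exo through the three-atom link C4–C3–C2 during insertion, helped by the fully substituted C4, and the seven-membered ring closes in the reductive elimination as a cis,cis-cyclohepta-1,4-diene whose C9=C10 bond is the silyl enol ether. C1 is the only new stereocentre and is set by C4: in the insertion transition state C10 lies near the C5–C6 plane and the C1 methyl group stands perpendicular to the nascent ring, so the conformer with the small hydroxyl group syn to it and the isopropyl group pseudo-equatorial avoids a 1,3-diaxial CH3/isopropyl contact and should place CH3 and OH on the same face. Regiochemistry needs no control, because the link dictates C5-to-C1 and C6-to-C7 bonding, the two cyclopropane CH2 groups are equivalent, and the E alkene keeps link and cyclopropane trans as the reaction requires. Chemoselectivity over alkyne oligomerisation is secured by dilution and by the donor siloxy group, which speeds ring cleavage and allows a moderate temperature.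

Step 14
Reactants: 25 (3R,8aR)-7-(tert-butyldimethylsilyloxy)-8a-methyl-3-(propan-2-yl)-1,2,3,5,6,8a-hexahydroazulen-3-ol
Product: 26 (3R,8aR)-3-hydroxy-8a-methyl-3-(propan-2-yl)-2,3,5,6,8,8a-hexahydroazulen-7(1H)-one
Conditions: Bu4NF, AcOH, THF, 0 °C
Reagents that add atoms: none
Why: Buffered fluoride cleaves the silyl enol ether at once, and the near-neutral medium spares the ionisable tertiary allylic alcohol.

Step 15
Reactants: 26 (3R,8aR)-3-hydroxy-8a-methyl-3-(propan-2-yl)-2,3,5,6,8,8a-hexahydroazulen-7(1H)-one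
Product: 30 (3R,8aR)-3-hydroxy-8a-methyl-6-methylidene-3-(propan-2-yl)-2,3,5,6,8,8a-hexahydroazulen-7(1H)-one, via dilithium enolate alkoxide 27 (not isolated), via Mannich base 28 (not isolated), via ammonium iodide 29 (not isolated)
Conditions: LiN(iPr)2 (2.3 equiv), THF, −78 °C; [Me2N=CH2]I, −78 °C to rt; then MeI, CH2Cl2, rt; then NaHCO3 (aq), rt
Reagents that add atoms: dimethyl(methylidene)ammonium iodide C=[N+](C)C.[I-]
Why: Kinetic deprotonation should occur at C8 because C10 is neopentyl, the enolate undergoes a Mannich reaction with the iminium salt, and quaternisation followed by Hofmann-type elimination gives the exocyclic enone.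

Step 16
Reactants: 30 (3R,8aR)-3-hydroxy-8a-methyl-6-methylidene-3-(propan-2-yl)-2,3,5,6,8,8a-hexahydroazulen-7(1H)-one
Product: 31 (3R,8aR)-8a-methyl-6-methylidene-3-(propan-2-yl)-1,2,3,5,6,7,8,8a-octahydroazulene-3,7-diol (C9 epimers)
Conditions: NaBH4, CeCl3·7H2O, MeOH, −78 to 0 °C
Reagents that add atoms: none
Why: Luche reduction gives clean 1,2-reduction of the enone, and the C9 configuration does not matter because it is lost in the next step.

Step 17
Reactants: 31 (3R,8aR)-8a-methyl-6-methylidene-3-(propan-2-yl)-1,2,3,5,6,7,8,8a-octahydroazulene-3,7-diol (C9 epimers)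
Product: 34 (3R,8aR)-6,8a-dimethyl-3-(propan-2-yl)-1,2,3,5,8,8a-hexahydroazulen-3-ol, via sulfonylhydrazine adduct 32 (not isolated), via allylic diazene 33 (not isolated)
Conditions: 2-O2NC6H4SO2NHNH2, PPh3, DEAD, THF, −30 °C; then rt
Reagents that add atoms: none
Why: Mitsunobu displacement by the arylsulfonyl hydrazide, loss of sulfinate and retro-ene loss of N2 from the allylic diazene (Myers reductive transposition) move the double bond to C8=C9 and turn the methylidene group into the C8 methyl group, while the tertiary alcohol cannot react.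

Step 18
Reactants: 34 (3R,8aR)-6,8a-dimethyl-3-(propan-2-yl)-1,2,3,5,8,8a-hexahydroazulen-3-ol
Product: 35 5β,6β-epoxide of 34 (1R,4R,5S,6R; C8=C9 retained)
Conditions: VO(acac)2 (5 mol %), t-BuOOH, CH2Cl2, 0 °C
Reagents that add atoms: tert-butyl hydroperoxide CC(C)(C)OO
Why: Vanadium-catalysed hydroxyl-directed epoxidation is specific for the allylic alcohol over the isolated C8=C9 alkene and delivers oxygen syn to C4–OH, which sets C6–O on the β face.

Step 19
Reactants: 35 5β,6β-epoxide of 34 (1R,4R,5S,6R; C8=C9 retained)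
Product: 36 (3R,3aS,4R,8aR)-6,8a-dimethyl-3-(propan-2-yl)-1,2,3,3a,4,5,8,8a-octahydroazulene-3,4-diol
Conditions: Cp2TiCl2, Zn, THF, rt; then 35, 1,4-cyclohexadiene, rt
Reagents that add atoms: none
Why: Trivalent titanium opens the oxirane homolytically to the more substituted C5 radical (Nugent–RajanBabu reductive opening, known to turn 2,3-epoxy alcohols into 1,3-diols), and hydrogen transfer should come from the α face because the β face carries the C1 methyl group and both titanium-bound oxygens, which gives the trans ring fusion.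

Step 20
Reactants: 36 (3R,3aS,4R,8aR)-6,8a-dimethyl-3-(propan-2-yl)-1,2,3,3a,4,5,8,8a-octahydroazulene-3,4-diol; 37 4-(benzyloxy)-3-methoxybenzoic acid
Product: 39 [(3R,3aS,4R,8aR)-3-hydroxy-6,8a-dimethyl-3-(propan-2-yl)-1,2,3,3a,4,5,8,8a-octahydroazulen-4-yl] 4-(benzyloxy)-3-methoxybenzoate, via mixed anhydride 38 (not isolated)
Conditions: 37, 2,4,6-Cl3C6H2COCl, Et3N, toluene, rt; then 36, DMAP, toluene, 60 °C
Reagents that add atoms: none
Why: Yamaguchi esterification activates the acid strongly enough for the hindered secondary C6 alcohol, while the tertiary C4 alcohol stays free.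

Step 21
Reactants: 39 [(3R,3aS,4R,8aR)-3-hydroxy-6,8a-dimethyl-3-(propan-2-yl)-1,2,3,3a,4,5,8,8a-octahydroazulen-4-yl] 4-(benzyloxy)-3-methoxybenzoate
Product: 40 8α,9α-epoxide of 39 (O-benzyl ether of the target; 1R,4R,5S,6R,8R,9S)
Conditions: mCPBA, NaHCO3, CH2Cl2, 0 °C
Reagents that add atoms: 3-chloroperoxybenzoic acid O=C(OO)c1cccc(Cl)c1
Why: Prilezhaev epoxidation of the only remaining alkene should take place on the α face, since the β face is covered by the C1 methyl group and the C6 aroyloxy group, and this sets C8 and C9 together.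

Step 22
Reactants: 40 8α,9α-epoxide of 39 (O-benzyl ether of the target; 1R,4R,5S,6R,8R,9S)
Product: 41 target CNP0254293.2
Conditions: H2 (1 atm), Pd/C, EtOAc, rt
Reagents that add atoms: none
Why: Hydrogenolysis of the benzyl aryl ether under neutral conditions frees the phenol, while the trialkyl oxirane, the alkyl benzoate and the tertiary alcohol are not benzylic and should survive.

Compound list
1 | tert-butyl(but-3-yn-1-yloxy)dimethylsilane | C#CCCO[Si](C)(C)C(C)(C)C | starting material
2 | (E)-[4-(tert-butyldimethylsilyloxy)-2-methylbut-1-en-1-yl]dimethylalane | C[Al](C)/C=C(\C)CCO[Si](C)(C)C(C)(C)C | intermediate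
3 | (E)-tert-butyl[(4-iodo-3-methylbut-3-en-1-yl)oxy]dimethylsilane | I/C=C(\C)CCO[Si](C)(C)C(C)(C)C | intermediate
4 | (1-ethoxycyclopropoxy)trimethylsilane | CCOC1(O[Si](C)(C)C)CC1 | starting material
5 | 1-ethoxycyclopropan-1-ol | CCOC1(O)CC1 | intermediate
6 | (E)-[4-(tert-butyldimethylsilyloxy)-2-methylbut-1-en-1-yl]lithium | [Li]/C=C(\C)CCO[Si](C)(C)C(C)(C)C | intermediate
7 | bromomagnesium 1-ethoxycyclopropan-1-olate | CCOC1(O[Mg]Br)CC1 | intermediate
8 | cyclopropanone | O=C1CC1 | intermediate
9 | 1-[(1E)-4-(tert-butyldimethylsilyloxy)-2-methylbut-1-en-1-yl]cyclopropan-1-ol | CC(C)(C)[Si](C)(C)OCC/C(C)=C/C1(O)CC1 | intermediate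
10 | tert-butyl{1-[(1E)-4-(tert-butyldimethylsilyloxy)-2-methylbut-1-en-1-yl]cyclopropoxy}dimethylsilane | CC(C)(C)[Si](C)(C)OCC/C(C)=C/C1(O[Si](C)(C)C(C)(C)C)CC1 | intermediate
11 | (3E)-4-[1-(tert-butyldimethylsilyloxy)cyclopropyl]-3-methylbut-3-en-1-ol | OCC/C(C)=C/C1(O[Si](C)(C)C(C)(C)C)CC1 | intermediate
12 | tert-butyl{1-[(1E)-4-iodo-2-methylbut-1-en-1-yl]cyclopropoxy}dimethylsilane | ICC/C(C)=C/C1(O[Si](C)(C)C(C)(C)C)CC1 | intermediate
13 | 3-methylbut-1-yne | CC(C)C#C | starting material
14 | (3-methylbut-1-yn-1-yl)lithium | CC(C)C#C[Li] | intermediate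
15 | 4-methylpent-2-yn-1-ol | CC(C)C#CCO | intermediate
16 | sodium cyclic alkenylalanate (five-membered O–Al chelate, Al on C4, two 2-methoxyethoxy ligands) | [Na+].COCCO[Al-]1(OCCOC)OCC=C1C(C)C | intermediate
17 | (Z)-3-iodo-4-methylpent-2-en-1-ol | OC/C=C(\I)C(C)C | intermediate
18 | {(3E)-4-[1-(tert-butyldimethylsilyloxy)cyclopropyl]-3-methylbut-3-en-1-yl}lithium | [Li]CC/C(C)=C/C1(O[Si](C)(C)C(C)(C)C)CC1 | intermediate
19 | lithium B-alkyl-B-methoxy-9-borabicyclo[3.3.1]nonane borate of 18 | [Li+].CO[B-]1(CC/C(C)=C/C2(O[Si](C)(C)C(C)(C)C)CC2)C2CCCC1CCC2 | intermediate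
20 | (2E,6E)-7-[1-(tert-butyldimethylsilyloxy)cyclopropyl]-6-methyl-3-(propan-2-yl)hepta-2,6-dien-1-ol | OC/C=C(/C(C)C)CC/C(C)=C/C1(O[Si](C)(C)C(C)(C)C)CC1 | intermediate
21 | [(2R,3R)-3-{(3E)-4-[1-(tert-butyldimethylsilyloxy)cyclopropyl]-3-methylbut-3-en-1-yl}-3-(propan-2-yl)oxiran-2-yl]methanol | OC[C@H]1O[C@@]1(C(C)C)CC/C(C)=C/C2(O[Si](C)(C)C(C)(C)C)CC2 | intermediate
22 | (2S,3R)-2-(chloromethyl)-3-{(3E)-4-[1-(tert-butyldimethylsilyloxy)cyclopropyl]-3-methylbut-3-en-1-yl}-3-(propan-2-yl)oxirane | ClC[C@H]1O[C@@]1(C(C)C)CC/C(C)=C/C2(O[Si](C)(C)C(C)(C)C)CC2 | intermediate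
23 | lithium (3R,6E)-1-chloro-7-[1-(tert-butyldimethylsilyloxy)cyclopropyl]-6-methyl-3-(propan-2-yl)hepta-1,6-dien-3-olate | [Li+].[O-][C@@](C=CCl)(C(C)C)CC/C(C)=C/C1(O[Si](C)(C)C(C)(C)C)CC1 | intermediate
24 | (3R,6E)-7-[1-(tert-butyldimethylsilyloxy)cyclopropyl]-6-methyl-3-(propan-2-yl)hept-6-en-1-yn-3-ol | C#C[C@](O)(C(C)C)CC/C(C)=C/C1(O[Si](C)(C)C(C)(C)C)CC1 | intermediate
25 | (3R,8aR)-7-(tert-butyldimethylsilyloxy)-8a-methyl-3-(propan-2-yl)-1,2,3,5,6,8a-hexahydroazulen-3-ol | CC(C)[C@]1(O)CC[C@]2(C)C=C(O[Si](C)(C)C(C)(C)C)CCC=C12 | intermediate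
26 | (3R,8aR)-3-hydroxy-8a-methyl-3-(propan-2-yl)-2,3,5,6,8,8a-hexahydroazulen-7(1H)-one | CC(C)[C@]1(O)CC[C@]2(C)CC(=O)CCC=C12 | intermediate
27 | dilithium C8=C9 enolate and C4 alkoxide of 26 | CC(C)[C@]1(O[Li])CC[C@]2(C)CC(O[Li])=CCC=C12 | intermediate
28 | C8-(dimethylaminomethyl) ketone (C8 epimers) | CC(C)[C@]1(O)CC[C@]2(C)CC(=O)C(CN(C)C)CC=C12 | intermediate
29 | C8-(trimethylammoniomethyl) ketone iodide (C8 epimers) | CC(C)[C@]1(O)CC[C@]2(C)CC(=O)C(C[N+](C)(C)C)CC=C12.[I-] | intermediate
30 | (3R,8aR)-3-hydroxy-8a-methyl-6-methylidene-3-(propan-2-yl)-2,3,5,6,8,8a-hexahydroazulen-7(1H)-one | CC(C)[C@]1(O)CC[C@]2(C)CC(=O)C(=C)CC=C12 | intermediate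
31 | (3R,8aR)-8a-methyl-6-methylidene-3-(propan-2-yl)-1,2,3,5,6,7,8,8a-octahydroazulene-3,7-diol (C9 epimers) | CC(C)[C@]1(O)CC[C@]2(C)CC(O)C(=C)CC=C12 | intermediate
32 | C9 N-(2-nitrophenylsulfonyl)hydrazine adduct | CC(C)[C@]1(O)CC[C@]2(C)CC(N(N)S(=O)(=O)c3ccccc3[N+](=O)[O-])C(=C)CC=C12 | intermediate
33 | C9 allylic diazene | CC(C)[C@]1(O)CC[C@]2(C)CC(N=N)C(=C)CC=C12 | intermediate
34 | (3R,8aR)-6,8a-dimethyl-3-(propan-2-yl)-1,2,3,5,8,8a-hexahydroazulen-3-ol | CC(C)[C@]1(O)CC[C@]2(C)CC=C(C)CC=C12 | intermediate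
35 | 5β,6β-epoxide of 34 (1R,4R,5S,6R) | CC(C)[C@]1(O)CC[C@]2(C)CC=C(C)C[C@H]3O[C@@]123 | intermediate
36 | (3R,3aS,4R,8aR)-6,8a-dimethyl-3-(propan-2-yl)-1,2,3,3a,4,5,8,8a-octahydroazulene-3,4-diol | CC(C)[C@]1(O)CC[C@]2(C)CC=C(C)C[C@@H](O)[C@@H]12 | intermediate
37 | 4-(benzyloxy)-3-methoxybenzoic acid | COc1cc(C(=O)O)ccc1OCc1ccccc1 | starting material
38 | 4-(benzyloxy)-3-methoxybenzoic 2,4,6-trichlorobenzoic anhydride | COc1cc(C(=O)OC(=O)c2c(Cl)cc(Cl)cc2Cl)ccc1OCc1ccccc1 | intermediate
39 | [(3R,3aS,4R,8aR)-3-hydroxy-6,8a-dimethyl-3-(propan-2-yl)-1,2,3,3a,4,5,8,8a-octahydroazulen-4-yl] 4-(benzyloxy)-3-methoxybenzoate | COc1cc(C(=O)O[C@@H]2CC(C)=CC[C@@]3(C)CC[C@@](O)(C(C)C)[C@H]23)ccc1OCc1ccccc1 | intermediate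
40 | 8α,9α-epoxide of 39, the O-benzyl ether of the target | COc1cc(C(=O)O[C@@H]2C[C@@]3(C)O[C@H]3C[C@@]3(C)CC[C@@](O)(C(C)C)[C@H]23)ccc1OCc1ccccc1 | intermediate
41 | CNP0254293.2, 4β-hydroxy-8α,9α-epoxy-6β-vanilloyloxydaucane (1R,4R,5S,6R,8R,9S) | COc1cc(C(=O)O[C@@H]2C[C@@]3(C)O[C@H]3C[C@@]3(C)CC[C@@](O)(C(C)C)[C@H]23)ccc1O | target

Total step count: 22. Longest linear sequence: 19 (steps 1, 3–6 and 9–22).

Steps most likely to fail

Step 13. The 1,3-induction from C4 may be too weak, so that both faces of the C1=C10 alkene react, or alkyne oligomerisation may outrun the cycloaddition. The fallback removes the stereocentre at C4 by raising its oxidation level, sets C1 by the catalyst, and then sets C4 from C1.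
- It starts from iodide 12, which is lithiated as in step 9 to 18.
- 18 is acylated with N-methoxy-N-methyl-3-(trimethylsilyl)prop-2-ynamide to the C6-trimethylsilyl ynone F1.
- K2CO3 in MeOH frees the terminal ynone F2.
- A cationic rhodium catalyst with a chiral bisphosphine, [Rh(BINAP)]SbF6 (required ligand antipode chosen after assignment of the product), forms the same C1–C5 and C6–C7 bonds and gives the bicyclic enone F3.
- iPrMgCl with CeCl3 at −78 °C should add 1,2 to the C4 ketone from the α face, opposite the angular methyl group. This rejoins the route at 25.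

Step 19. The C5 radical may be trapped by a second trivalent titanium, followed by β-elimination of a titanium alkoxide (deoxygenation or allylic transposition). Alternatively, hydrogen may be transferred to the β face. The fallback makes C5–H by a concerted syn addition and corrects C6 afterwards.
- It starts from 34. One equivalent of mCPBA at low temperature should take the remote, unhindered C8=C9 alkene first, from the α face, to give the 8α,9α-epoxy dienol F4.
- BH3·SMe2 followed by NaBO3 adds H and OH syn from the α face, with boron on C6, to give the 4β,6α-diol F5.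
- Dess–Martin periodinane gives the β-hydroxy ketone F6.
- Narasaka–Prasad reduction (Et2BOMe, NaBH4, −78 °C), with hydride arriving on the open α face, gives the syn 4β,6β-diol F7.
- Esterification with 37 through 38, as in step 20, rejoins the route at 40.

Step 3. Cyclopropanone may oligomerise or be enolised faster than it is captured, or the hemiacetal may protonate the alkenyllithium. The fallback builds the three-membered ring by carbenoid addition instead.
- It starts from 3. Vinyllithium 6 is acylated with N-methoxy-N-methylacetamide to the E enone F8.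
- Kinetic deprotonation of the acetyl methyl group with LiN(iPr)2 and trapping with TBSOTf gives the 2-siloxy diene F9.
- Furukawa-modified Simmons–Smith cyclopropanation (Et2Zn, CH2I2, one equivalent) should attack the electron-rich enol ether double bond selectively. This rejoins the route at 10.

Further compounds
F1 | step 13 | C6-trimethylsilyl ynone, (E)-7-[1-(tert-butyldimethylsilyloxy)cyclopropyl]-6-methyl-1-(trimethylsilyl)hept-6-en-1-yn-3-one | C[Si](C)(C)C#CC(=O)CC/C(C)=C/C1(O[Si](C)(C)C(C)(C)C)CC1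
F2 | step 13 | terminal ynone, (E)-7-[1-(tert-butyldimethylsilyloxy)cyclopropyl]-6-methylhept-6-en-1-yn-3-one | C#CC(=O)CC/C(C)=C/C1(O[Si](C)(C)C(C)(C)C)CC1
F3 | step 13 | bicyclic enone, (8aR)-7-(tert-butyldimethylsilyloxy)-8a-methyl-1,5,6,8a-tetrahydroazulen-3(2H)-one | O=C1CC[C@]2(C)C=C(O[Si](C)(C)C(C)(C)C)CCC=C12
F4 | step 19 | 8α,9α-epoxy dienol, the 8α,9α-epoxide of 34 with C5=C6 retained | CC(C)[C@]1(O)CC[C@]2(C)C[C@@H]3O[C@]3(C)CC=C12
F5 | step 19 | 4β,6α-diol with 5α-H and 8α,9α-epoxide | CC(C)[C@]1(O)CC[C@]2(C)C[C@@H]3O[C@]3(C)C[C@H](O)[C@@H]12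
F6 | step 19 | β-hydroxy ketone, C6 ketone with 4β-OH, 5α-H and 8α,9α-epoxide | CC(C)[C@]1(O)CC[C@]2(C)C[C@@H]3O[C@]3(C)CC(=O)[C@@H]12
F7 | step 19 | syn 4β,6β-diol with 5α-H and 8α,9α-epoxide | CC(C)[C@]1(O)CC[C@]2(C)C[C@@H]3O[C@]3(C)C[C@@H](O)[C@@H]12
F8 | step 3 | E enone, (E)-6-(tert-butyldimethylsilyloxy)-4-methylhex-3-en-2-one | CC(=O)/C=C(\C)CCO[Si](C)(C)C(C)(C)C
F9 | step 3 | 2-siloxy diene, (E)-2,6-bis(tert-butyldimethylsilyloxy)-4-methylhexa-1,3-diene | C=C(O[Si](C)(C)C(C)(C)C)/C=C(\C)CCO[Si](C)(C)C(C)(C)C
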